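**Retrosynthetic overview**
- The strategy rests on this feature: the C5–C6 bond and the C9 carbonyl of the bicyclo[3.3.1]nonane (ring C1–C8–C7–C6–C5–C9, C8 = CMe2) correspond to one enol ether C9(OMe)=C5 of a mirror-symmetric 2,6-dimethoxycyclohexa-2,5-diene and a carbene carbon C6 held on C1 through C7(=O)–C8Me2.
- Endgame: C3–aroyl bond by acylation of the C3 vinyllithium; C1– and C5–geranyl bonds by bridgehead enolate alkylation of the vinylogous methyl ester (C5 first, C1 after moving the O-methyl group from O2 to O4); C4 oxygen by allylic oxidation.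
- C7 exo-prenyl: radical allylation of a C7 xanthate from the outer face, then cross-metathesis. A direct hydride reduction of the 7,9-dione would take C9 first, so C9 is reduced and silylated while C7 is masked as its enolate, and C9 is re-oxidised before the radical step.
- Core: diazoketone 6 → (1R,5R)-dione 8 by copper–bis(oxazoline) cyclopropanation of one enantiotopic enol ether, then acid cleavage of the donor–acceptor bond C6–C9.
- Ring order: ring C1–C2–C3–C4–C5–C9 is the former arene (Birch reduction); ring C1–C8–C7–C6–C5–C9 closes in the key step.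

Key step: step 4

Remark: locants follow the target throughout (C1 next to C8Me2, C9 the bridging carbonyl; exo = away from the C2–C4 bridge, endo = toward it); the carbinol centres at C9 (10–15) and C7 (12–16) are drawn as the expected major epimers and are erased in steps 10 and 11; the ligand antipode in step 4 is the one that leads to (1R,5R)-8; the target is drawn as its C4-enol tautomer.

**Step 1**
Reactants: 1 2-(2,6-dimethoxyphenyl)acetic acid
Product: 3 2-(2,6-dimethoxyphenyl)-2-methylpropanoic acid, via lithium 2-(2,6-dimethoxyphenyl)propanoate 2 (not isolated)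
Conditions: LDA (2.2 equiv), THF, −78 → 0 °C; MeI; then LDA (1.2 equiv), 0 °C; MeI; aq. HCl
Reagents that add atoms: iodomethane, CI
Why: Enediolate (carboxylic acid dianion) alkylation: LDA forms the dianion of the arylacetic acid, which is C-methylated, and a second deprotonation and methylation in the same flask should build the quaternary carbon without an ester detour.

**Step 2**
Reactants: 3 2-(2,6-dimethoxyphenyl)-2-methylpropanoic acid
Product: 4 2-(2,6-dimethoxycyclohexa-2,5-dien-1-yl)-2-methylpropanoic acid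
Conditions: Li, NH3 (l), THF, t-BuOH, −78 °C; NH4Cl; cold NaH2PO4 buffer (pH 5–6), extract, use crude
Reagents that add atoms: none
Why: Birch reduction: the carboxylate is inert and the two methoxy-bearing carbons stay sp2, so protonation should fall on the ring carbon between them and on the para carbon to give the symmetric bis(enol ether), which the cold buffered work-up preserves.

**Step 3**
Reactants: 4 2-(2,6-dimethoxycyclohexa-2,5-dien-1-yl)-2-methylpropanoic acid
Product: 6 1-diazo-3-(2,6-dimethoxycyclohexa-2,5-dien-1-yl)-3-methylbutan-2-one, via isobutyl carbonic mixed anhydride 5 (not isolated)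
Conditions: i-BuOCOCl, Et3N, THF, −15 °C; then CH2N2 (excess), Et2O, 0 → 20 °C
Reagents that add atoms: diazomethane, C=[N+]=[N-]; isobutyl chloroformate, CC(C)COC(Cl)=O (its atoms stay only in 5)
Why: Acylation of diazomethane by a mixed carbonic anhydride (Arndt–Eistert-type diazoketone synthesis), a path also used for α,α-disubstituted acids, should work here because the medium stays basic throughout and the two enol ethers never meet acid.

**Step 4**
Reactants: 6 1-diazo-3-(2,6-dimethoxycyclohexa-2,5-dien-1-yl)-3-methylbutan-2-one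
Product: 8 (1R,5R)-2-methoxy-8,8-dimethylbicyclo[3.3.1]non-2-ene-7,9-dione, via methoxycyclopropyl ketone 7 (not isolated)
Conditions: [Cu(MeCN)4]PF6 (5 mol %), C2-symmetric bis(oxazoline) ligand (t-Bu-box type, 6 mol %), toluene, 25 → 50 °C, slow addition of 6; then PPTS (0.2 equiv), THF–H2O 10:1, 0 → 20 °C
Reagents that add atoms: water, O
Why: The Cu(I)–box complex converts the diazo ketone into an electrophilic copper carbenoid at C6, which adds across one electron-rich enol ether C5=C9(OMe) in an intramolecular [2+1] cycloaddition (closest known reaction: catalytic asymmetric intramolecular cyclopropanation of α-diazo ketones onto cyclohexadiene bis(enol ethers)) to give cyclopropane 7, in which a five-membered ketone ring C6–C7–C8–C1–C9 is cis-fused to the three-membered ring. In 7 the C6–C9 bond lies between the methoxy donor on C9 and the C7 carbonyl acceptor, so mild acid should cleave only this bond; the C9 oxocarbenium ion is hydrolysed to the ketone and the C7 enol is protonated at C6. The ring C1–C8–C7–C6–C5–C9 is closed by the new C5–C6 bond, first as a five-membered ring in the cyclopropanation and then enlarged by one atom when C6–C9 breaks, while ring C1–C2–C3–C4–C5–C9 is the old diene ring. C1 and C5 are set together by the catalyst alone, because 6 has a mirror plane through C1 and C4 and its two enol ethers are enantiotopic; the tether reaches only the diene face that carries it, so the configuration at C1 follows from which enol ether reacts. The step needs cyclopropanation to win over C–H insertion at the doubly allylic C4H2, which the nucleophilic enol ether, the five-membered transition state and the gem-dimethyl group should secure, and it needs the remaining enol ether C2=C3 to survive, which the much greater lability of the push–pull cyclopropane toward PPTS at 0 °C should secure.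

**Step 5**
Reactants: 8 (1R,5R)-2-methoxy-8,8-dimethylbicyclo[3.3.1]non-2-ene-7,9-dione
Product: 10 9-hydroxy-2-methoxy-8,8-dimethylbicyclo[3.3.1]non-2-en-7-one (bridgeheads as in 8; 9-OH over the C6–C8 bridge), via C7 lithium enolate 9 (not isolated)
Conditions: LDA (1.1 equiv), THF, −78 °C; DIBAL-H (1.5 equiv), −78 °C; aq. Rochelle salt
Reagents that add atoms: none
Why: Hydride would reduce the exposed bridging C9 ketone of 8 before the neopentyl C7 ketone, so this is used deliberately: LDA turns the only enolisable carbonyl (C7, toward C6; C9 is flanked by two bridgeheads) into its lithium enolate (in situ enolate protection), DIBAL-H then reduces C9 alone from the face over the sp2 C2–C3 bridge and away from the axial C8 methyl, and aqueous work-up returns the C7 ketone.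

**Step 6**
Reactants: 10 9-hydroxy-2-methoxy-8,8-dimethylbicyclo[3.3.1]non-2-en-7-one
Product: 11 2-methoxy-8,8-dimethyl-9-(triethylsilyloxy)bicyclo[3.3.1]non-2-en-7-one
Conditions: TESOTf, 2,6-lutidine, CH2Cl2, −78 → 0 °C
Reagents that add atoms: triethylsilyl trifluoromethanesulfonate, CC[Si](CC)(CC)OS(=O)(=O)C(F)(F)F
Why: Silylation with a silyl triflate and a hindered pyridine base should cap even the crowded C9 carbinol without touching the ketone or the acid-labile enol ether.

**Step 7**
Reactants: 11 2-methoxy-8,8-dimethyl-9-(triethylsilyloxy)bicyclo[3.3.1]non-2-en-7-one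
Product: 12 2-methoxy-8,8-dimethyl-9-(triethylsilyloxy)bicyclo[3.3.1]non-2-en-7-ol (7-OH endo)
Conditions: NaBH4, MeOH, 0 → 20 °C
Reagents that add atoms: none
Why: Borohydride reduction of the single remaining ketone should proceed from the open outer face to give the endo alcohol, a centre that is erased at the radical stage, so either epimer serves.

**Step 8**
Reactants: 12 2-methoxy-8,8-dimethyl-9-(triethylsilyloxy)bicyclo[3.3.1]non-2-en-7-ol
Product: 14 O-[2-methoxy-8,8-dimethyl-9-(triethylsilyloxy)bicyclo[3.3.1]non-2-en-7-yl] S-methyl carbonodithioate, via sodium xanthate 13 (not isolated)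
Conditions: NaH, imidazole (cat.), THF, 0 → 20 °C; CS2; MeI
Reagents that add atoms: carbon disulfide, S=C=S; iodomethane, CI
Why: Standard xanthate formation (alkoxide addition to CS2, then S-methylation), which works on hindered secondary alkoxides and leaves the silyl ether and enol ether alone.

**Step 9**
Reactants: 14 O-[2-methoxy-8,8-dimethyl-9-(triethylsilyloxy)bicyclo[3.3.1]non-2-en-7-yl] S-methyl carbonodithioate
Product: 15 O-(9-hydroxy-2-methoxy-8,8-dimethylbicyclo[3.3.1]non-2-en-7-yl) S-methyl carbonodithioate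
Conditions: TBAF, AcOH (1:1), THF, 0 → 20 °C
Reagents that add atoms: none
Why: Acetic acid-buffered fluoride should cleave the labile triethylsilyl ether at silicon while the xanthate and the enol ether are exposed to neither strong base nor acid.

**Step 10**
Reactants: 15 O-(9-hydroxy-2-methoxy-8,8-dimethylbicyclo[3.3.1]non-2-en-7-yl) S-methyl carbonodithioate
Product: 16 O-(2-methoxy-8,8-dimethyl-9-oxobicyclo[3.3.1]non-2-en-7-yl) S-methyl carbonodithioate
Conditions: Dess–Martin periodinane, pyridine, CH2Cl2, 0 → 20 °C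
Reagents that add atoms: none
Why: Dess–Martin oxidation under pyridine buffering should return the planar C9 carbonyl without affecting the xanthate or enol ether, so that no C9 substituent leans over the outer face of C7 in the radical step.

**Step 11**
Reactants: 16 O-(2-methoxy-8,8-dimethyl-9-oxobicyclo[3.3.1]non-2-en-7-yl) S-methyl carbonodithioate
Product: 17 7-exo-allyl-2-methoxy-8,8-dimethylbicyclo[3.3.1]non-2-en-9-one (bridgeheads as in 8)
Conditions: allylSnBu3 (8 equiv, about 1 M), AIBN (0.2 equiv, in portions), PhH, 80 °C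
Reagents that add atoms: allyltributylstannane, C=CC[Sn](CCCC)(CCCC)CCCC
Why: Keck radical allylation: Bu3Sn• adds to the thiocarbonyl, β-scission gives the secondary C7 radical, and this adds to the allylstannane with loss of Bu3Sn•; the new C7 centre should be exo because the inner lobe of the radical points into the cleft at C2=C3 (about 3 Å away), leaving only the outer face to the stannane, whose high concentration should also outrun transannular addition to C3.

**Step 12**
Reactants: 17 7-exo-allyl-2-methoxy-8,8-dimethylbicyclo[3.3.1]non-2-en-9-one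
Product: 18 7-exo-allyl-2-methoxy-8,8-dimethylbicyclo[3.3.1]non-2-ene-4,9-dione
Conditions: CrO3 (15 equiv), 3,5-dimethylpyrazole (15 equiv), CH2Cl2, −20 °C
Reagents that add atoms: chromium trioxide, O=[Cr](=O)=O
Why: Allylic oxidation with the CrO3–3,5-dimethylpyrazole complex should take the C4 methylene, which is activated by the electron-rich enol ether and leads to a stable vinylogous ester, in preference to the allylic CH2 of the monosubstituted side-chain alkene and the bridgehead C–H.

**Step 13**
Reactants: 18 7-exo-allyl-2-methoxy-8,8-dimethylbicyclo[3.3.1]non-2-ene-4,9-dione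
Product: 19 2-methoxy-8,8-dimethyl-7-exo-(3-methylbut-2-enyl)bicyclo[3.3.1]non-2-ene-4,9-dione
Conditions: 2-methylbut-2-ene (excess), Grubbs II (5 mol %), CH2Cl2, 40 °C
Reagents that add atoms: 2-methylbut-2-ene, CC=C(C)C
Why: Olefin cross-metathesis of the terminal allyl group with 2-methylbut-2-ene should give the prenyl group and propene while the trisubstituted vinylogous ester C=C stays inert; the step is placed before any geranyl group is present because geranyl chains would be truncated under the same conditions.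

**Step 14**
Reactants: 19 2-methoxy-8,8-dimethyl-7-exo-(3-methylbut-2-enyl)bicyclo[3.3.1]non-2-ene-4,9-dione; 20 geranyl bromide
Product: 22 5-geranyl-2-methoxy-8,8-dimethyl-7-exo-(3-methylbut-2-enyl)bicyclo[3.3.1]non-2-ene-4,9-dione, via C5 bridgehead lithium enolate 21 (not isolated)
Conditions: LDA (1.3 equiv), THF, −78 °C; 20 (2 equiv), −78 → 0 °C
Reagents that add atoms: geranyl bromide (20), CC(C)=CCC/C(C)=C/CBr
Why: Bridgehead enolate alkylation of a bicyclo[3.3.1]nonane vinylogous ester: LDA should remove C5–H, which is α′ to the C4 carbonyl and α to C9=O (C1–H is only γ, and the vinylic C3–H calls for LiTMP), and the cage-held carbanion is alkylated by the allylic bromide with its configuration fixed by the bicycle.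

**Step 15**
Reactants: 22 5-geranyl-2-methoxy-8,8-dimethyl-7-exo-(3-methylbut-2-enyl)bicyclo[3.3.1]non-2-ene-4,9-dione
Product: 23 5-geranyl-4-hydroxy-8,8-dimethyl-7-exo-(3-methylbut-2-enyl)bicyclo[3.3.1]non-3-ene-2,9-dione (β-diketone in enol form)
Conditions: LiCl (10 equiv), DMSO, 120 °C; dilute citric acid work-up
Reagents that add atoms: none
Why: Krapcho-type SN2 demethylation of the vinylogous ester by chloride should release the stabilised diketonate under neutral conditions that spare the three trisubstituted alkenes and the C9 ketone.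

**Step 16**
Reactants: 23 5-geranyl-4-hydroxy-8,8-dimethyl-7-exo-(3-methylbut-2-enyl)bicyclo[3.3.1]non-3-ene-2,9-dione
Product: 24 5-geranyl-4-methoxy-8,8-dimethyl-7-exo-(3-methylbut-2-enyl)bicyclo[3.3.1]non-3-ene-2,9-dione
Conditions: TMSCHN2 (2 equiv), MeOH–PhMe 1:4, 20 °C; chromatography; regioisomer 22 returned to step 15
Reagents that add atoms: (trimethylsilyl)diazomethane, C[Si](C)(C)C=[N+]=[N-]
Why: O-Methylation of the β-diketone with a diazoalkane should give both enol ether regioisomers; the isomer with OMe on C4 and the carbonyl on C2 (now next to C1–H) is separated, and the other isomer is compound 22, which is recycled.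

**Step 17**
Reactants: 24 5-geranyl-4-methoxy-8,8-dimethyl-7-exo-(3-methylbut-2-enyl)bicyclo[3.3.1]non-3-ene-2,9-dione; 20 geranyl bromide
Product: 26 1,5-digeranyl-4-methoxy-8,8-dimethyl-7-exo-(3-methylbut-2-enyl)bicyclo[3.3.1]non-3-ene-2,9-dione, via C1 bridgehead lithium enolate 25 (not isolated)
Conditions: LDA (1.5 equiv), THF, −78 °C; 20 (3 equiv), −78 → −20 °C
Reagents that add atoms: geranyl bromide (20), CC(C)=CCC/C(C)=C/CBr
Why: Second bridgehead enolate alkylation: after the O-methyl transposition C1–H is α′ to the C2 carbonyl, and deprotonation and allylation at this bridgehead next to a gem-dimethyl group is the same reaction type used for bridgehead prenylation in this ring system.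

**Step 18**
Reactants: 27 3,4-dihydroxybenzoic acid
Product: 28 tert-butyldimethylsilyl 3,4-bis(tert-butyldimethylsilyloxy)benzoate
Conditions: TBSCl (3.5 equiv), imidazole (7 equiv), DMF, 20 °C
Reagents that add atoms: tert-butyldimethylsilyl chloride, CC(C)(C)[Si](C)(C)Cl
Why: Imidazole-promoted silylation should cap both phenols and the acid in one operation.

**Step 19**
Reactants: 28 tert-butyldimethylsilyl 3,4-bis(tert-butyldimethylsilyloxy)benzoate
Product: 29 3,4-bis(tert-butyldimethylsilyloxy)benzoyl chloride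
Conditions: (COCl)2 (1.2 equiv), DMF (cat.), CH2Cl2, 0 → 20 °C; evaporate, use crude
Reagents that add atoms: oxalyl chloride, ClC(=O)C(Cl)=O
Why: Silyl esters are converted directly into acid chlorides by oxalyl chloride–DMF under neutral conditions, with no HCl formed, so the aryl silyl ethers should survive.

**Step 20**
Reactants: 26 1,5-digeranyl-4-methoxy-8,8-dimethyl-7-exo-(3-methylbut-2-enyl)bicyclo[3.3.1]non-3-ene-2,9-dione; 29 3,4-bis(tert-butyldimethylsilyloxy)benzoyl chloride
Product: 31 3-[3,4-bis(tert-butyldimethylsilyloxy)benzoyl]-1,5-digeranyl-4-methoxy-8,8-dimethyl-7-exo-(3-methylbut-2-enyl)bicyclo[3.3.1]non-3-ene-2,9-dione, via C3 vinyllithium 30 (not isolated)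
Conditions: LiTMP (2 equiv), THF, −78 °C; 29 (2.5 equiv), −78 → −40 °C
Reagents that add atoms: 3,4-bis(tert-butyldimethylsilyloxy)benzoyl chloride (29), ClC(=O)c1ccc(O[Si](C)(C)C(C)(C)C)c(O[Si](C)(C)C(C)(C)C)c1
Why: With both bridgeheads quaternary, LiTMP should remove the vinylic C3–H between the methoxy group and the carbonyl (alkoxy-directed α-lithiation of a β-alkoxy enone), and the vinyllithium is C-acylated by the aroyl chloride.

**Step 21**
Reactants: 31 3-[3,4-bis(tert-butyldimethylsilyloxy)benzoyl]-1,5-digeranyl-4-methoxy-8,8-dimethyl-7-exo-(3-methylbut-2-enyl)bicyclo[3.3.1]non-3-ene-2,9-dione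
Product: 32 (1S,5S,7R)-3-(3,4-dihydroxybenzoyl)-1,5-bis[(2E)-3,7-dimethylocta-2,6-dien-1-yl]-4-hydroxy-8,8-dimethyl-7-(3-methylbut-2-en-1-yl)bicyclo[3.3.1]non-3-ene-2,9-dione (target)
Conditions: LiOH·H2O (10 equiv), 1,4-dioxane–H2O 4:1 (degassed, Ar), 90 °C; then 1 M HCl to pH 3, 0 °C
Reagents that add atoms: lithium hydroxide, [Li+].[OH-]
Why: Hydroxide should cleave the methyl vinylogous ester by addition–elimination at C4 and both aryl silyl ethers by attack at silicon in one operation, oxygen-free conditions protect the catecholate, and acidification gives the enolised β-triketone with no stereocentre touched.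

**Compound list**
1 | 2-(2,6-dimethoxyphenyl)acetic acid | COc1cccc(OC)c1CC(=O)O | starting material
2 | lithium 2-(2,6-dimethoxyphenyl)propanoate (racemic) | COc1cccc(OC)c1C(C)C(=O)[O-].[Li+] | intermediate
3 | 2-(2,6-dimethoxyphenyl)-2-methylpropanoic acid | COc1cccc(OC)c1C(C)(C)C(=O)O | intermediate
4 | 2-(2,6-dimethoxycyclohexa-2,5-dien-1-yl)-2-methylpropanoic acid | COC1=CCC=C(OC)C1C(C)(C)C(=O)O | intermediate
5 | isobutyl carbonic mixed anhydride of 4 | COC1=CCC=C(OC)C1C(C)(C)C(=O)OC(=O)OCC(C)C | intermediate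
6 | 1-diazo-3-(2,6-dimethoxycyclohexa-2,5-dien-1-yl)-3-methylbutan-2-one | COC1=CCC=C(OC)C1C(C)(C)C(=O)C=[N+]=[N-] | intermediate
7 | 6,9-cyclo-2,9-dimethoxy-8,8-dimethylbicyclo[3.3.1]non-2-en-7-one (cyclopropane C5–C6–C9, cis-fused) | COC1=CC[C@@H]2[C@@H]3C(=O)C(C)(C)[C@H]1[C@]23OC | intermediate
8 | (1R,5R)-2-methoxy-8,8-dimethylbicyclo[3.3.1]non-2-ene-7,9-dione | [C@H]12CC(=O)C(C)(C)[C@H](C(OC)=CC1)C2=O | intermediate
9 | C7 lithium enolate of 8 (C6=C7–OLi) | [C@H]12C=C([O-])C(C)(C)[C@H](C(OC)=CC1)C2=O.[Li+] | intermediate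
10 | 9-hydroxy-2-methoxy-8,8-dimethylbicyclo[3.3.1]non-2-en-7-one (bridgeheads as in 8; 9-OH over the C6–C8 bridge) | [C@H]12CC(=O)C(C)(C)[C@H](C(OC)=CC1)[C@H]2O | intermediate
11 | 2-methoxy-8,8-dimethyl-9-(triethylsilyloxy)bicyclo[3.3.1]non-2-en-7-one | [C@H]12CC(=O)C(C)(C)[C@H](C(OC)=CC1)[C@H]2O[Si](CC)(CC)CC | intermediate
12 | 2-methoxy-8,8-dimethyl-9-(triethylsilyloxy)bicyclo[3.3.1]non-2-en-7-ol (7-OH endo) | [C@H]12C[C@H](O)C(C)(C)[C@H](C(OC)=CC1)[C@H]2O[Si](CC)(CC)CC | intermediate
13 | sodium O-alkyl dithiocarbonate of 12 | [C@H]12C[C@H](OC(=S)[S-])C(C)(C)[C@H](C(OC)=CC1)[C@H]2O[Si](CC)(CC)CC.[Na+] | intermediate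
14 | O-[2-methoxy-8,8-dimethyl-9-(triethylsilyloxy)bicyclo[3.3.1]non-2-en-7-yl] S-methyl carbonodithioate | [C@H]12C[C@H](OC(=S)SC)C(C)(C)[C@H](C(OC)=CC1)[C@H]2O[Si](CC)(CC)CC | intermediate
15 | O-(9-hydroxy-2-methoxy-8,8-dimethylbicyclo[3.3.1]non-2-en-7-yl) S-methyl carbonodithioate | [C@H]12C[C@H](OC(=S)SC)C(C)(C)[C@H](C(OC)=CC1)[C@H]2O | intermediate
16 | O-(2-methoxy-8,8-dimethyl-9-oxobicyclo[3.3.1]non-2-en-7-yl) S-methyl carbonodithioate (7-endo; bridgeheads as in 8) | [C@H]12C[C@H](OC(=S)SC)C(C)(C)[C@H](C(OC)=CC1)C2=O | intermediate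
17 | 7-exo-allyl-2-methoxy-8,8-dimethylbicyclo[3.3.1]non-2-en-9-one | [C@H]12C[C@@H](CC=C)C(C)(C)[C@H](C(OC)=CC1)C2=O | intermediate
18 | 7-exo-allyl-2-methoxy-8,8-dimethylbicyclo[3.3.1]non-2-ene-4,9-dione | [C@H]12C[C@@H](CC=C)C(C)(C)[C@H](C(OC)=CC1=O)C2=O | intermediate
19 | 2-methoxy-8,8-dimethyl-7-exo-(3-methylbut-2-enyl)bicyclo[3.3.1]non-2-ene-4,9-dione | [C@H]12C[C@@H](CC=C(C)C)C(C)(C)[C@H](C(OC)=CC1=O)C2=O | intermediate
20 | geranyl bromide | CC(C)=CCC/C(C)=C/CBr | starting material
21 | C5 bridgehead lithium derivative of 19 | [Li][C@]12C[C@@H](CC=C(C)C)C(C)(C)[C@H](C(OC)=CC1=O)C2=O | intermediate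
22 | 5-geranyl-2-methoxy-8,8-dimethyl-7-exo-(3-methylbut-2-enyl)bicyclo[3.3.1]non-2-ene-4,9-dione | CC(C)=CCC/C(C)=C/C[C@]12C[C@@H](CC=C(C)C)C(C)(C)[C@H](C(OC)=CC1=O)C2=O | intermediate
23 | 5-geranyl-4-hydroxy-8,8-dimethyl-7-exo-(3-methylbut-2-enyl)bicyclo[3.3.1]non-3-ene-2,9-dione | CC(C)=CCC/C(C)=C/C[C@]12C[C@@H](CC=C(C)C)C(C)(C)[C@H](C(=O)C=C1O)C2=O | intermediate
24 | 5-geranyl-4-methoxy-8,8-dimethyl-7-exo-(3-methylbut-2-enyl)bicyclo[3.3.1]non-3-ene-2,9-dione | CC(C)=CCC/C(C)=C/C[C@]12C[C@@H](CC=C(C)C)C(C)(C)[C@H](C(=O)C=C1OC)C2=O | intermediate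
25 | C1 bridgehead lithium derivative of 24 | CC(C)=CCC/C(C)=C/C[C@]12C[C@@H](CC=C(C)C)C(C)(C)[C@]([Li])(C(=O)C=C1OC)C2=O | intermediate
26 | 1,5-digeranyl-4-methoxy-8,8-dimethyl-7-exo-(3-methylbut-2-enyl)bicyclo[3.3.1]non-3-ene-2,9-dione | CC(C)=CCC/C(C)=C/C[C@]12C[C@@H](CC=C(C)C)C(C)(C)[C@](C/C=C(\C)CCC=C(C)C)(C(=O)C=C1OC)C2=O | intermediate
27 | 3,4-dihydroxybenzoic acid | OC(=O)c1ccc(O)c(O)c1 | starting material
28 | tert-butyldimethylsilyl 3,4-bis(tert-butyldimethylsilyloxy)benzoate | CC(C)(C)[Si](C)(C)OC(=O)c1ccc(O[Si](C)(C)C(C)(C)C)c(O[Si](C)(C)C(C)(C)C)c1 | intermediate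
29 | 3,4-bis(tert-butyldimethylsilyloxy)benzoyl chloride | ClC(=O)c1ccc(O[Si](C)(C)C(C)(C)C)c(O[Si](C)(C)C(C)(C)C)c1 | intermediate
30 | C3 vinyllithium of 26 | CC(C)=CCC/C(C)=C/C[C@]12C[C@@H](CC=C(C)C)C(C)(C)[C@](C/C=C(\C)CCC=C(C)C)(C(=O)C([Li])=C1OC)C2=O | intermediate
31 | 3-[3,4-bis(tert-butyldimethylsilyloxy)benzoyl]-1,5-digeranyl-4-methoxy-8,8-dimethyl-7-exo-(3-methylbut-2-enyl)bicyclo[3.3.1]non-3-ene-2,9-dione | CC(C)=CCC/C(C)=C/C[C@]12C[C@@H](CC=C(C)C)C(C)(C)[C@](C/C=C(\C)CCC=C(C)C)(C(=O)C(C(=O)c3ccc(O[Si](C)(C)C(C)(C)C)c(O[Si](C)(C)C(C)(C)C)c3)=C1OC)C2=O | intermediate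
32 | (1S,5S,7R)-3-(3,4-dihydroxybenzoyl)-1,5-bis[(2E)-3,7-dimethylocta-2,6-dien-1-yl]-4-hydroxy-8,8-dimethyl-7-(3-methylbut-2-en-1-yl)bicyclo[3.3.1]non-3-ene-2,9-dione | CC(C)=CCC/C(C)=C/C[C@]12C[C@@H](CC=C(C)C)C(C)(C)[C@](C/C=C(\C)CCC=C(C)C)(C(=O)C(C(=O)c3ccc(O)c(O)c3)=C1O)C2=O | target

**Step count**
Total: 21 steps. Longest linear sequence: 19 steps (steps 1–17, 20, 21); steps 18–19 make the aroyl chloride.

**Steps most likely to fail**

Step 4. The copper catalyst may discriminate poorly between the two enantiotopic enol ethers on this simple keto carbenoid, or the carbenoid may be diverted into C–H insertion at C4H2 or into dimerisation. The fallback sets out from 4 and returns at 8, and it moves to an acceptor/acceptor carbenoid, the substrate class on which this asymmetric cyclopropanation is best developed. Mixed anhydride 5 (made as in step 3) is condensed with lithiated methyl phenyl sulfone (2 equiv, THF, −78 °C) to give the β-keto sulfone 3-(2,6-dimethoxycyclohexa-2,5-dien-1-yl)-3-methyl-1-(phenylsulfonyl)butan-2-one F1. Diazo transfer (p-acetamidobenzenesulfonyl azide, Et3N, MeCN) gives the α-diazo-β-keto sulfone F2. Cu(I)–bis(oxazoline) cyclopropanation gives the 6-phenylsulfonyl cyclopropane F3, which is opened in the same pot (PPTS, wet THF) to the 6-phenylsulfonyl-7,9-dione F4 (C6 epimers). SmI2 (THF–MeOH, −78 °C) then removes the sulfone to give 8.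

Step 11. The C7 radical may be trapped from the wrong face, or it may add across the cleft to C3 of the facing enol ether before it meets the stannane. The fallback sets out from 8 and returns at 19, and it sets C7 by hydrogen delivery to a C6=C7 alkene rather than by C–C bond formation at a radical. KHMDS and PhNTf2 (THF, −78 °C) convert the only enolisable ketone into the C6=C7 enol triflate F5. Suzuki–Miyaura coupling with 3-methylbut-2-enylboronic acid pinacol ester under α-selective conditions (Pd catalyst, K3PO4) gives the 7-prenyl-2,6-diene F6. Hydrogenation with a cationic Ir(I) or Rh(I) catalyst ([Ir(cod)(PCy3)(py)]PF6, CH2Cl2, H2) follows. The two ring alkenes C2=C3 and C6=C7 face each other like the arms of a chelating 1,5-diene, so the metal held between them should deliver hydrogen to the inner face of C6=C7 and leave the prenyl group exo, and the unchelated side-chain alkene should react later. This should give 2-methoxy-8,8-dimethyl-7-exo-prenylbicyclo[3.3.1]non-2-en-9-one F7. Allylic oxidation as in step 12 then gives 19.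

Step 12. The chromium oxidant may over-oxidise the product, attack the allyl side chain, or stall at low conversion. The fallback sets out from 17 and returns at 18, and it builds the C4 oxygen by ionic steps from the C2 ketone instead of by C–H oxidation. Aqueous oxalic acid in THF hydrolyses the enol ether to the 2,9-dione F8. LDA followed by N-tert-butylbenzenesulfinimidoyl chloride (Mukaiyama dehydrogenation; only C3 can be deprotonated) gives the C3=C4 enone F9. Copper-catalysed conjugate borylation (CuCl, xantphos, NaOt-Bu, B2pin2, MeOH) gives the C4 boronate F10, which is not isolated and is oxidised with NaBO3 to the β-hydroxy ketone F11 (C4 epimers). Dess–Martin oxidation gives the 2,4,9-trione F12, and TMSCHN2 gives 18 together with its O-methyl regioisomer, which is separated.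

**Further compounds**
F1 | step 4 | 3-(2,6-dimethoxycyclohexa-2,5-dien-1-yl)-3-methyl-1-(phenylsulfonyl)butan-2-one | COC1=CCC=C(OC)C1C(C)(C)C(=O)CS(=O)(=O)c1ccccc1
F2 | step 4 | 1-diazo-3-(2,6-dimethoxycyclohexa-2,5-dien-1-yl)-3-methyl-1-(phenylsulfonyl)butan-2-one | COC1=CCC=C(OC)C1C(C)(C)C(=O)C(=[N+]=[N-])S(=O)(=O)c1ccccc1
F3 | step 4 | 6,9-cyclo-2,9-dimethoxy-8,8-dimethyl-6-(phenylsulfonyl)bicyclo[3.3.1]non-2-en-7-one | COC1=CC[C@@H]2[C@]3(S(=O)(=O)c4ccccc4)C(=O)C(C)(C)[C@H]1[C@]23OC
F4 | step 4 | 2-methoxy-8,8-dimethyl-6-(phenylsulfonyl)bicyclo[3.3.1]non-2-ene-7,9-dione (bridgeheads as in 8; C6 epimers) | [C@H]12C(S(=O)(=O)c3ccccc3)C(=O)C(C)(C)[C@H](C(OC)=CC1)C2=O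
F5 | step 11 | 2-methoxy-8,8-dimethyl-9-oxobicyclo[3.3.1]nona-2,6-dien-7-yl trifluoromethanesulfonate | [C@H]12C=C(OS(=O)(=O)C(F)(F)F)C(C)(C)[C@H](C(OC)=CC1)C2=O
F6 | step 11 | 2-methoxy-8,8-dimethyl-7-(3-methylbut-2-enyl)bicyclo[3.3.1]nona-2,6-dien-9-one | [C@H]12C=C(CC=C(C)C)C(C)(C)[C@H](C(OC)=CC1)C2=O
F7 | step 11 | 2-methoxy-8,8-dimethyl-7-exo-(3-methylbut-2-enyl)bicyclo[3.3.1]non-2-en-9-one | [C@H]12C[C@@H](CC=C(C)C)C(C)(C)[C@H](C(OC)=CC1)C2=O
F8 | step 12 | 7-exo-allyl-8,8-dimethylbicyclo[3.3.1]nonane-2,9-dione | [C@H]12C[C@@H](CC=C)C(C)(C)[C@H](C(=O)CC1)C2=O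
F9 | step 12 | 7-exo-allyl-8,8-dimethylbicyclo[3.3.1]non-3-ene-2,9-dione | [C@H]12C[C@@H](CC=C)C(C)(C)[C@H](C(=O)C=C1)C2=O
F10 | step 12 | 7-exo-allyl-8,8-dimethyl-4-(4,4,5,5-tetramethyl-1,3,2-dioxaborolan-2-yl)bicyclo[3.3.1]nonane-2,9-dione (C4 epimers) | [C@H]12C[C@@H](CC=C)C(C)(C)[C@H](C(=O)CC1B3OC(C)(C)C(C)(C)O3)C2=O
F11 | step 12 | 7-exo-allyl-4-hydroxy-8,8-dimethylbicyclo[3.3.1]nonane-2,9-dione (C4 epimers) | [C@H]12C[C@@H](CC=C)C(C)(C)[C@H](C(=O)CC1O)C2=O
F12 | step 12 | 7-exo-allyl-8,8-dimethylbicyclo[3.3.1]nonane-2,4,9-trione | [C@H]12C[C@@H](CC=C)C(C)(C)[C@H](C(=O)CC1=O)C2=O
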